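Side product counts double in the percentages asked for, and it comes from one step, in which starting complex meets complex with two exchanged.

| setting | north-west | north | south-west | east | west |
|---|---|---|---|---|---|
| starting complex | 0.092 M | 0.092 M (fed, over 2.5 min) | 0.092 M | 0.092 M | 0.092 M (in portions, 4, over 2.5 min) |
| incoming ligand | 1.50 equiv | 1.50 equiv | 1.50 equiv (fed, over 2.5 min) | 1.50 equiv (fed, over 40 s) | 1.50 equiv |
| leaving ligand | 0.500 equiv | 0.500 equiv | 0.500 equiv | 0.500 equiv | 0.500 equiv |
| time | 3.0 min | 3.0 min | 3.0 min | 3.0 min | 3.0 min |
| remark | everything together at the start | all else is in the flask from the start; the feed brings no volume worth counting | all else is in the flask from the start; the feed brings no volume worth counting | all else is in the flask from the start; the feed brings no volume worth counting | first portion at the start, last at 2.5 min |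

    starting complex + incoming ligand → leaving ligand + complex with one exchanged (k1 = 0.0953 M⁻¹ s⁻¹)
    complex with two exchanged + incoming ligand → leaving ligand + complex with three exchanged (k2 = 0.0485 M⁻¹ s⁻¹)
    complex with one exchanged + incoming ligand → leaving ligand + complex with two exchanged (k3 = 0.0360 M⁻¹ s⁻¹)
    starting complex + complex with two exchanged → side product (k4 = 0.362 M⁻¹ s⁻¹)

* the flask that comes out highest in amount of side product, in percent of the starting complex charged; "all alike" if 1.5 percentage points covers them all (north-west / north / south-west / east / west / all alike)
* amount of side product at the end, in percent of the starting complex charged, north-west
* amount of side product at the end, in percent of the starting complex charged, north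
* amount of side product at the end, in percent of the starting complex charged, south-west
* amount of side product at the end, in percent of the starting complex charged, east
* amount of side product at the end, in percent of the starting complex charged, west

- percentages count the starting complex that a species holds: one side product counts as two
- run time (north-west): 3.0 min

Let m be the fraction of the charge standing as starting complex and x the incoming ligand in equivalents. Complex with two exchanged can react with starting complex, at 0.362 M⁻¹ s⁻¹ times m, or go on to complex with three exchanged, at 0.0485 M⁻¹ s⁻¹ times x. So I carry the capture share, the branching ratio of that complex: the first term over the sum of both.

At the charge in north-west, m is one and x is 1.50 equiv, so the share is 83.3%. But that holds for a moment, so I go round again. Step one alone, the other concentrations as charged, gives starting complex a half-life of 0.88 min in north-west, so for that moment I take m as half. In that step each complex lost takes one ligand, so I take x as 1.00. The side-product term still leads, and the capture share at that point is 78.9%. Side product counts double, so the captured part of complex with two exchanged shows up twice in the answer. This gives no amount, and my reckoning stops here.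

The forecast puts north-west highest: 19%, then east 17.5%, north 14%, west 13.5% and south-west 10.5%. Its ground is that “Side product needs starting complex and the twice-exchanged complex present together”.

North-west does come out highest at 18.1%, with east 16.0%, west 11.5%, north 11.2% and south-west 9.07%. Against its complex with three exchanged, north-west's side product, counted once each, gives a share so far of 77.0%, summed over the run, against my 78.9% for a single moment. South-west gives 82.4% the same way. Neither flask is at rest at 3.00 min. By 30.0 min, side product reaches 37.8% in south-west and 37.5% in north-west, where starting complex has fallen to 0%, the share so far to 54.8%, and incoming ligand to 1.39%, while 17.0% stands as complex with two exchanged.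

The constants stand for no real mixture; the run is a simulation.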